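**Retrosynthetic overview**

1. Target 14 ⇐ benzophenone 12: the CH2 bridge between C1 and C1′ of the two identical resorcinol rings A/A′ is carried as a diaryl ketone (C=O → CH2 last). Ring A numbering: C1 bridge, C2 OMe, C4 OH, C6 CH2CH2–ring B.
2. 12 ⇐ acyclic cross-conjugated diynone 8 + 2 × diene 9: a two-directional double Diels–Alder/aromatisation builds rings A and A′ together (four C–C bonds) around the ketone carbon. The polarisation of each ynone places OMe at C2, OH at C4 and the chain at C6 in both rings.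
3. 8 ⇐ diynol 7 ⇐ 2 × alkyne 4 + ethyl formate 5 (the formate carbon is the future bridge carbon).
4. 4 ⇐ zingerone 1, which supplies ring B with its OMe/OH and the CH2CH2 tether (methyl ketone → terminal alkyne).
5. Ring order: ring B is bought; rings A and A′ are formed together in step 5; the precursor 8 contains only the two bought guaiacyl rings.

Key step: step 5

Remarks on the chemistry: the target has no stereocentre and is achiral, so the compound itself is the "single enantiomer" and no stereocontrol is needed. Lithium salts of numbered compounds (enolate, acetylides, alkoxides) are treated as the same compound and are not numbered separately. LDA and n-BuLi are used as commercial solutions.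

**Step 1**
Reactants: 1 zingerone, 4-(4-hydroxy-3-methoxyphenyl)butan-2-one
Product: 2 4-[3-methoxy-4-(triisopropylsilyloxy)phenyl]butan-2-one
Conditions: TIPSCl, imidazole, DMF, rt
Reagents that add atoms: triisopropylsilyl chloride, CC(C)[Si](Cl)(C(C)C)C(C)C
Why: Imidazole-promoted silylation of a phenol; the TIPS ether masks the acidic ring B phenol against LDA, n-BuLi and the silyloxy diene and is removed later by fluoride.

**Step 2**
Reactants: 2 4-[3-methoxy-4-(triisopropylsilyloxy)phenyl]butan-2-one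
Product: 4 [4-(but-3-yn-1-yl)-2-methoxyphenoxy]triisopropylsilane, via diethyl 4-[3-methoxy-4-(triisopropylsilyloxy)phenyl]but-1-en-2-yl phosphate 3 (not isolated)
Conditions: LDA (1.05 equiv), THF, −78 °C; ClP(O)(OEt)2, −78 °C → rt; then LDA (2.3 equiv), −78 °C → rt; H2O
Reagents that add atoms: none
Why: Kinetic deprotonation at the methyl group, O-phosphorylation to the terminal enol phosphate and LDA-induced β-elimination of diethyl phosphate (methyl ketone → terminal alkyne via the enol phosphate) should give the acetylide, protonated on quench; the aryl TIPS ether is inert to the hindered amide base.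

**Step 3**
Reactants: 4 [4-(but-3-yn-1-yl)-2-methoxyphenoxy]triisopropylsilane (2.1 equiv); 5 ethyl formate (1 equiv)
Product: 7 1,9-bis[3-methoxy-4-(triisopropylsilyloxy)phenyl]nona-3,6-diyn-5-ol, via 5-[3-methoxy-4-(triisopropylsilyloxy)phenyl]pent-2-ynal 6 (not isolated)
Conditions: n-BuLi, THF, −78 °C; HCO2Et, −78 → 0 °C; H2O
Reagents that add atoms: none
Why: Twofold addition of a lithium acetylide to a formate ester (addition–elimination to ynal 6, then fast 1,2-addition of the second acetylide) is the standard entry to symmetric 1,4-diyn-3-ols and installs the future bridge carbon.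

**Step 4**
Reactants: 7 1,9-bis[3-methoxy-4-(triisopropylsilyloxy)phenyl]nona-3,6-diyn-5-ol
Product: 8 1,9-bis[3-methoxy-4-(triisopropylsilyloxy)phenyl]nona-3,6-diyn-5-one
Conditions: Dess–Martin periodinane, CH2Cl2, 0 °C → rt; product used promptly
Reagents that add atoms: none
Why: Dess–Martin oxidation of a doubly propargylic secondary alcohol to the 1,4-diyn-3-one under neutral, non-nucleophilic conditions that leave the aryl silyl ethers and electron-rich arenes untouched.

**Step 5**
Reactants: 8 1,9-bis[3-methoxy-4-(triisopropylsilyloxy)phenyl]nona-3,6-diyn-5-one; 9 1,1-dimethoxy-3-(trimethylsilyloxy)buta-1,3-diene (5 equiv)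
Product: 12 bis{4-hydroxy-2-[2-(4-hydroxy-3-methoxyphenyl)ethyl]-6-methoxyphenyl}methanone, via bis[6,6-dimethoxy-2-(2-{3-methoxy-4-(triisopropylsilyloxy)phenyl}ethyl)-4-(trimethylsilyloxy)cyclohexa-1,4-dien-1-yl]methanone 10 (not isolated), via bis[2-methoxy-6-(2-{3-methoxy-4-(triisopropylsilyloxy)phenyl}ethyl)-4-(trimethylsilyloxy)phenyl]methanone 11 (not isolated)
Conditions: PhMe, 60 → 110 °C (sealed); then TBAF, AcOH, THF, 0 °C → rt; dilute HCl work-up
Reagents that add atoms: none
Why: Each ynone arm of 8 should act as dienophile toward the electron-rich diene 9 in a polarity-matched, probably asynchronous [4+2] cycloaddition (diene CH2 terminus to the chain-bearing β-alkyne carbon, acetal carbon to the α-carbon next to C=O) to give bis(cyclohexa-1,4-diene) 10; thermal loss of one methanol per ring aromatises it to 11, and buffered fluoride then frees all four phenols. The closest known reaction type is the Diels–Alder/aromatisation of 1,1-dimethoxy-3-silyloxybutadienes with alkynyl esters, aldehydes and ketones to give 4-hydroxy-2-methoxyaryl carbonyl compounds, run here twice on one cross-conjugated 1,4-diyn-3-one. Both six-membered rings A and A′ are closed by intermolecular [4+2] cycloaddition (two C–C bonds per ring, bonds C1–C2 and C5–C6 of each ring), no ring is closed intramolecularly, and no stereocentre is created because the sp3 centres of 10 disappear on aromatisation. The step needs regioselectivity in both cycloadditions; the ketone carbon of 8 secures it by making the chain-bearing alkyne carbons the electrophilic β-positions, and the diene has a single nucleophilic terminus, so OMe must end up ortho and OH para to the carbonyl carbon, with the CH2CH2Ar chain at the other ortho position. It also needs the second cycloaddition to proceed on the hindered aryl alkynyl ketone left after the first, which is still an activated ynone and should be driven by excess diene at 110 °C. Because both arms are identical, no mono/bis differentiation is required.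

**Step 6**
Reactants: 12 bis{4-hydroxy-2-[2-(4-hydroxy-3-methoxyphenyl)ethyl]-6-methoxyphenyl}methanone
Product: 14 4,4'-methylenebis{3-[2-(4-hydroxy-3-methoxyphenyl)ethyl]-5-methoxyphenol} (target), via bis{4-hydroxy-2-[2-(4-hydroxy-3-methoxyphenyl)ethyl]-6-methoxyphenyl}methanol 13 (not isolated)
Conditions: Et3SiH (6 equiv), TFA, CH2Cl2, 0 °C → rt
Reagents that add atoms: none
Why: Ionic hydrogenation of a diaryl ketone: protonation and hydride transfer from the silane give benzhydrol 13, which ionises to the diarylmethyl cation stabilised by two para-OH and two ortho-OMe groups and is reduced again to the CH2 bridge; excess silane is meant to trap this cation before any Friedel–Crafts side reaction.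

**Compound list**

1 | zingerone, 4-(4-hydroxy-3-methoxyphenyl)butan-2-one | CC(=O)CCc1ccc(O)c(OC)c1 | starting material
2 | 4-[3-methoxy-4-(triisopropylsilyloxy)phenyl]butan-2-one | CC(=O)CCc1ccc(O[Si](C(C)C)(C(C)C)C(C)C)c(OC)c1 | intermediate
3 | diethyl 4-[3-methoxy-4-(triisopropylsilyloxy)phenyl]but-1-en-2-yl phosphate | C=C(CCc1ccc(O[Si](C(C)C)(C(C)C)C(C)C)c(OC)c1)OP(=O)(OCC)OCC | intermediate
4 | [4-(but-3-yn-1-yl)-2-methoxyphenoxy]triisopropylsilane | C#CCCc1ccc(O[Si](C(C)C)(C(C)C)C(C)C)c(OC)c1 | intermediate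
5 | ethyl formate | CCOC=O | starting material
6 | 5-[3-methoxy-4-(triisopropylsilyloxy)phenyl]pent-2-ynal | O=CC#CCCc1ccc(O[Si](C(C)C)(C(C)C)C(C)C)c(OC)c1 | intermediate
7 | 1,9-bis[3-methoxy-4-(triisopropylsilyloxy)phenyl]nona-3,6-diyn-5-ol | OC(C#CCCc1ccc(O[Si](C(C)C)(C(C)C)C(C)C)c(OC)c1)C#CCCc1ccc(O[Si](C(C)C)(C(C)C)C(C)C)c(OC)c1 | intermediate
8 | 1,9-bis[3-methoxy-4-(triisopropylsilyloxy)phenyl]nona-3,6-diyn-5-one | O=C(C#CCCc1ccc(O[Si](C(C)C)(C(C)C)C(C)C)c(OC)c1)C#CCCc1ccc(O[Si](C(C)C)(C(C)C)C(C)C)c(OC)c1 | intermediate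
9 | 1,1-dimethoxy-3-(trimethylsilyloxy)buta-1,3-diene | C=C(O[Si](C)(C)C)C=C(OC)OC | starting material
10 | bis[6,6-dimethoxy-2-(2-{3-methoxy-4-(triisopropylsilyloxy)phenyl}ethyl)-4-(trimethylsilyloxy)cyclohexa-1,4-dien-1-yl]methanone | O=C(C1=C(CCc2ccc(O[Si](C(C)C)(C(C)C)C(C)C)c(OC)c2)CC(O[Si](C)(C)C)=CC1(OC)OC)C1=C(CCc2ccc(O[Si](C(C)C)(C(C)C)C(C)C)c(OC)c2)CC(O[Si](C)(C)C)=CC1(OC)OC | intermediate
11 | bis[2-methoxy-6-(2-{3-methoxy-4-(triisopropylsilyloxy)phenyl}ethyl)-4-(trimethylsilyloxy)phenyl]methanone | O=C(c1c(CCc2ccc(O[Si](C(C)C)(C(C)C)C(C)C)c(OC)c2)cc(O[Si](C)(C)C)cc1OC)c1c(CCc2ccc(O[Si](C(C)C)(C(C)C)C(C)C)c(OC)c2)cc(O[Si](C)(C)C)cc1OC | intermediate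
12 | bis{4-hydroxy-2-[2-(4-hydroxy-3-methoxyphenyl)ethyl]-6-methoxyphenyl}methanone | O=C(c1c(CCc2ccc(O)c(OC)c2)cc(O)cc1OC)c1c(CCc2ccc(O)c(OC)c2)cc(O)cc1OC | intermediate
13 | bis{4-hydroxy-2-[2-(4-hydroxy-3-methoxyphenyl)ethyl]-6-methoxyphenyl}methanol | OC(c1c(CCc2ccc(O)c(OC)c2)cc(O)cc1OC)c1c(CCc2ccc(O)c(OC)c2)cc(O)cc1OC | intermediate
14 | 4,4'-methylenebis{3-[2-(4-hydroxy-3-methoxyphenyl)ethyl]-5-methoxyphenol} (CNP0079383.0) | COc1cc(CCc2cc(O)cc(OC)c2Cc2c(CCc3ccc(O)c(OC)c3)cc(O)cc2OC)ccc1O | target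

**Step count**

Total steps: 6. Longest linear sequence: 6 (1 → 2 → 4 → 7 → 8 → 12 → 14).

**Steps most likely to fail**

Step 5. After the first benzannulation the remaining alkyne sits on a hindered, electron-rich aryl ketone, so the second cycloaddition may be slower than thermal loss or hydrolysis of the diene. The diynone may also be consumed by conjugate addition or oligomerisation, so that the two-directional closure stops half-way. The fallback sets out from 4 and returns at 12; it builds the A rings one at a time, each on a singly activated alkyne, and gives up the two-directional economy. Alkyne 4 is lithiated (n-BuLi, THF, −78 °C) and formylated with DMF (inverse quench into aqueous KH2PO4) to give ynal 6, now isolated. Cycloaddition of 6 with diene 9 (PhMe, 60 °C) gives 6,6-dimethoxy-2-(2-{3-methoxy-4-(triisopropylsilyloxy)phenyl}ethyl)-4-(trimethylsilyloxy)cyclohexa-1,4-diene-1-carbaldehyde F1, which on treatment with dilute HCl in THF should aromatise and lose the TMS group to give 4-hydroxy-2-methoxy-6-(2-{3-methoxy-4-(triisopropylsilyloxy)phenyl}ethyl)benzaldehyde F2. Silylation (TIPSCl, imidazole, DMF) gives 2-methoxy-6-(2-{3-methoxy-4-(triisopropylsilyloxy)phenyl}ethyl)-4-(triisopropylsilyloxy)benzaldehyde F3. Addition of the lithium acetylide of 4 (THF, −78 °C) gives racemic 1-[2-methoxy-6-(2-{3-methoxy-4-(triisopropylsilyloxy)phenyl}ethyl)-4-(triisopropylsilyloxy)phenyl]-5-[3-methoxy-4-(triisopropylsilyloxy)phenyl]pent-2-yn-1-ol F4. Dess–Martin oxidation gives 1-[2-methoxy-6-(2-{3-methoxy-4-(triisopropylsilyloxy)phenyl}ethyl)-4-(triisopropylsilyloxy)phenyl]-5-[3-methoxy-4-(triisopropylsilyloxy)phenyl]pent-2-yn-1-one F5. A second cycloaddition with 9 (PhMe, 110 °C) gives [6,6-dimethoxy-2-(2-{3-methoxy-4-(triisopropylsilyloxy)phenyl}ethyl)-4-(trimethylsilyloxy)cyclohexa-1,4-dien-1-yl][2-methoxy-6-(2-{3-methoxy-4-(triisopropylsilyloxy)phenyl}ethyl)-4-(triisopropylsilyloxy)phenyl]methanone F6, which should aromatise on heating to [2-methoxy-6-(2-{3-methoxy-4-(triisopropylsilyloxy)phenyl}ethyl)-4-(trimethylsilyloxy)phenyl][2-methoxy-6-(2-{3-methoxy-4-(triisopropylsilyloxy)phenyl}ethyl)-4-(triisopropylsilyloxy)phenyl]methanone F7. TBAF/AcOH as in step 5 then gives 12.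

Step 6. Hydride delivery to the tetra-ortho-substituted carbonyl may be too slow. In TFA the diarylmethyl cation may instead be intercepted by a ring B carbon (seven-membered Friedel–Crafts closure), or the electron-rich diarylmethane may suffer acid-induced C–C cleavage at the bridge. The fallback sets out from 12 and returns at 14 without any cationic intermediate. Per-benzylation (BnBr, K2CO3, DMF) gives bis{4-(benzyloxy)-2-[2-(4-(benzyloxy)-3-methoxyphenyl)ethyl]-6-methoxyphenyl}methanone F8. Nucleophilic hydride reduction (LiAlH4, THF, reflux) gives bis{4-(benzyloxy)-2-[2-(4-(benzyloxy)-3-methoxyphenyl)ethyl]-6-methoxyphenyl}methanol F9. One hydrogenolysis (H2, Pd/C, EtOAc/MeOH with a little AcOH) should remove the doubly benzylic hydroxyl and all four benzyl groups to give 14.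

Step 4. The cross-conjugated diynone is a double Michael acceptor; acetate, acetic acid, water or silica gel may add to it or trigger oligomerisation between oxidation and key step. The fallback sets out from 4 and returns at 8, reaching the ketone oxidation level without an oxidation. The lithium acetylide of 4 is acylated with N-methoxy-N-methylcarbamoyl chloride (THF, −78 °C) to give the Weinreb amide N-methoxy-N-methyl-5-[3-methoxy-4-(triisopropylsilyloxy)phenyl]pent-2-ynamide F10. A second equivalent of the lithium acetylide of 4 adds to F10 (Weinreb ketone synthesis); the ketone is released only on inverse quench into cold dilute acid, and the dried extract of 8 is taken directly into step 5.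

**Further compounds**

F1 | step 5 | 6,6-dimethoxy-2-(2-{3-methoxy-4-(triisopropylsilyloxy)phenyl}ethyl)-4-(trimethylsilyloxy)cyclohexa-1,4-diene-1-carbaldehyde | O=CC1=C(CCc2ccc(O[Si](C(C)C)(C(C)C)C(C)C)c(OC)c2)CC(O[Si](C)(C)C)=CC1(OC)OC
F2 | step 5 | 4-hydroxy-2-methoxy-6-(2-{3-methoxy-4-(triisopropylsilyloxy)phenyl}ethyl)benzaldehyde | O=Cc1c(CCc2ccc(O[Si](C(C)C)(C(C)C)C(C)C)c(OC)c2)cc(O)cc1OC
F3 | step 5 | 2-methoxy-6-(2-{3-methoxy-4-(triisopropylsilyloxy)phenyl}ethyl)-4-(triisopropylsilyloxy)benzaldehyde | O=Cc1c(CCc2ccc(O[Si](C(C)C)(C(C)C)C(C)C)c(OC)c2)cc(O[Si](C(C)C)(C(C)C)C(C)C)cc1OC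
F4 | step 5 | 1-[2-methoxy-6-(2-{3-methoxy-4-(triisopropylsilyloxy)phenyl}ethyl)-4-(triisopropylsilyloxy)phenyl]-5-[3-methoxy-4-(triisopropylsilyloxy)phenyl]pent-2-yn-1-ol (racemic) | OC(C#CCCc1ccc(O[Si](C(C)C)(C(C)C)C(C)C)c(OC)c1)c1c(CCc2ccc(O[Si](C(C)C)(C(C)C)C(C)C)c(OC)c2)cc(O[Si](C(C)C)(C(C)C)C(C)C)cc1OC
F5 | step 5 | 1-[2-methoxy-6-(2-{3-methoxy-4-(triisopropylsilyloxy)phenyl}ethyl)-4-(triisopropylsilyloxy)phenyl]-5-[3-methoxy-4-(triisopropylsilyloxy)phenyl]pent-2-yn-1-one | O=C(C#CCCc1ccc(O[Si](C(C)C)(C(C)C)C(C)C)c(OC)c1)c1c(CCc2ccc(O[Si](C(C)C)(C(C)C)C(C)C)c(OC)c2)cc(O[Si](C(C)C)(C(C)C)C(C)C)cc1OC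
F6 | step 5 | [6,6-dimethoxy-2-(2-{3-methoxy-4-(triisopropylsilyloxy)phenyl}ethyl)-4-(trimethylsilyloxy)cyclohexa-1,4-dien-1-yl][2-methoxy-6-(2-{3-methoxy-4-(triisopropylsilyloxy)phenyl}ethyl)-4-(triisopropylsilyloxy)phenyl]methanone | O=C(C1=C(CCc2ccc(O[Si](C(C)C)(C(C)C)C(C)C)c(OC)c2)CC(O[Si](C)(C)C)=CC1(OC)OC)c1c(CCc2ccc(O[Si](C(C)C)(C(C)C)C(C)C)c(OC)c2)cc(O[Si](C(C)C)(C(C)C)C(C)C)cc1OC
F7 | step 5 | [2-methoxy-6-(2-{3-methoxy-4-(triisopropylsilyloxy)phenyl}ethyl)-4-(trimethylsilyloxy)phenyl][2-methoxy-6-(2-{3-methoxy-4-(triisopropylsilyloxy)phenyl}ethyl)-4-(triisopropylsilyloxy)phenyl]methanone | O=C(c1c(CCc2ccc(O[Si](C(C)C)(C(C)C)C(C)C)c(OC)c2)cc(O[Si](C)(C)C)cc1OC)c1c(CCc2ccc(O[Si](C(C)C)(C(C)C)C(C)C)c(OC)c2)cc(O[Si](C(C)C)(C(C)C)C(C)C)cc1OC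
F8 | step 6 | bis{4-(benzyloxy)-2-[2-(4-(benzyloxy)-3-methoxyphenyl)ethyl]-6-methoxyphenyl}methanone | O=C(c1c(CCc2ccc(OCc3ccccc3)c(OC)c2)cc(OCc2ccccc2)cc1OC)c1c(CCc2ccc(OCc3ccccc3)c(OC)c2)cc(OCc2ccccc2)cc1OC
F9 | step 6 | bis{4-(benzyloxy)-2-[2-(4-(benzyloxy)-3-methoxyphenyl)ethyl]-6-methoxyphenyl}methanol | OC(c1c(CCc2ccc(OCc3ccccc3)c(OC)c2)cc(OCc2ccccc2)cc1OC)c1c(CCc2ccc(OCc3ccccc3)c(OC)c2)cc(OCc2ccccc2)cc1OC
F10 | step 4 | N-methoxy-N-methyl-5-[3-methoxy-4-(triisopropylsilyloxy)phenyl]pent-2-ynamide | CON(C)C(=O)C#CCCc1ccc(O[Si](C(C)C)(C(C)C)C(C)C)c(OC)c1
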